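## Retrosynthetic overview
1. Cut both oxirane C–O bonds. The (S)-epoxide comes from enantioselective oxygen-atom transfer to the 1,1-disubstituted alkene of the matching 2-arylallyl bis-isobutyrate. This is done last, so the labile benzylic epoxide is never carried forward.
2. The alkene bis-isobutyrate comes from double O-acylation of a 2-(2-hydroxyaryl)allyl alcohol.
3. That diol comes from a Suzuki–Miyaura coupling of an ortho-bromophenol with an α-boryl allyl alcohol made in the flask from propargyl alcohol and B2pin2.
4. The bromophenol comes from regioselective bromination of 4-methoxy-3-methylphenol.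
5. Ring order: the arene is bought. The oxirane is the only ring built, and it is formed in the final step.

Assumption: the three numbered starting materials are catalogue chemicals, and the facial sense written for step 4 is a model-based prediction to be checked on the first run against material from the fallback (the mirror-image catalyst pair is equally accessible).

Abbreviations: SIMes = 1,3-dimesitylimidazolidin-2-ylidene; Me2N-PDP = 1,1'-bis{[4-(dimethylamino)pyridin-2-yl]methyl}-2,2'-bipyrrolidine; pin = pinacolato.

## Route

Step 1
Reactants: 1 4-methoxy-3-methylphenol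
Product: 2 2-bromo-4-methoxy-5-methylphenol
Conditions: NBS (1.0 equiv), MeCN, 0 °C, dark
Reagents that add atoms: N-bromosuccinimide, O=C1CCC(=O)N1Br
Why: Electrophilic aromatic bromination, in which the free OH is the strongest director, its para position is blocked by OMe, and of its two ortho positions only the one para to the methyl group is unhindered, so a single regioisomer is expected and no stereocentre is formed.

Step 2
Reactants: 2 2-bromo-4-methoxy-5-methylphenol; 3 propargyl alcohol; 4 bis(pinacolato)diboron
Product: 6 2-(3-hydroxyprop-1-en-2-yl)-4-methoxy-5-methylphenol, via alkenylboronate 5 (not isolated)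
Conditions: 3 (1.4 equiv), 4 (1.4 equiv), (SIMes)CuCl (2 mol %), NaOtBu (4 mol %), MeOH (1.5 equiv), THF, −50 → −15 °C; then 2 (1.0 equiv), Pd(OAc)2 (2 mol %), SPhos (4 mol %), K3PO4 (3 equiv), H2O, 60 °C
Reagents that add atoms: none
Why: Copper-catalysed α-selective protoboration of a propargylic terminal alkyne (syn Cu–Bpin addition puts boron on the internal carbon, then MeOH protonolysis) is followed in the same flask by Suzuki–Miyaura coupling, which tolerates both free OH groups and with SPhos handles the electron-rich ortho-bromophenol; no stereocentre is formed.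

Step 3
Reactants: 6 2-(3-hydroxyprop-1-en-2-yl)-4-methoxy-5-methylphenol
Product: 7 2-{5-methoxy-4-methyl-2-[(2-methylpropanoyl)oxy]phenyl}prop-2-en-1-yl 2-methylpropanoate
Conditions: (iPrCO)2O (3 equiv), DMAP (10 mol %), pyridine, 0 °C → rt
Reagents that add atoms: isobutyric anhydride, CC(C)C(=O)OC(=O)C(C)C
Why: DMAP-catalysed nucleophilic acyl substitution esterifies the phenol and the primary allylic alcohol together under non-acidic conditions, which spares the acid-sensitive ortho-hydroxystyrene unit; no stereocentre is formed.

Step 4
Reactants: 7 2-{5-methoxy-4-methyl-2-[(2-methylpropanoyl)oxy]phenyl}prop-2-en-1-yl 2-methylpropanoate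
Product: 8 [(2S)-2-{5-methoxy-4-methyl-2-[(2-methylpropanoyl)oxy]phenyl}oxiran-2-yl]methyl 2-methylpropanoate
Conditions: Fe(OTf)2[(S,S)-Me2N-PDP] (2 mol %), N-(1,8-naphthaloyl)-L-isoleucine (4 mol %), 30% aq H2O2 (1.8 equiv, syringe pump, 30 min), MeCN, −30 °C
Reagents that add atoms: hydrogen peroxide, OO
Why: Proposed new method: the amino-acid carboxylate binds cis to the Fe–OOH unit of the divalent-iron precatalyst after oxidation and assists heterolytic O–O cleavage to a formally pentavalent oxoiron carboxylate, which transfers oxygen in a concerted electrophilic way to the only alkene, so both oxirane C–O bonds and the quaternary stereocentre are made in one event; the C2-symmetric bipyrrolidine backbone and the naphthalimide wall of the co-ligand leave one open quadrant for the flexible CH2OCOiPr arm while the twisted ortho-acyloxyaryl ring lies against the imide, exposing the Re face of the aryl-bearing carbon and giving (S); the closest known reaction type is the non-heme iron/H2O2 asymmetric epoxidation of simple α-alkylstyrenes, which has not been shown on 2-arylallyl esters or on ortho-oxygenated aryl groups; only catalytic acid and −30 °C are used, so the acid-labile benzylic epoxide and both esters should survive.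

## Compound list
1 | 4-methoxy-3-methylphenol | COc1ccc(O)cc1C | starting material
2 | 2-bromo-4-methoxy-5-methylphenol | COc1cc(Br)c(O)cc1C | intermediate
3 | prop-2-yn-1-ol (propargyl alcohol) | C#CCO | starting material
4 | bis(pinacolato)diboron | CC1(C)OB(OC1(C)C)B1OC(C)(C)C(C)(C)O1 | starting material
5 | 2-(4,4,5,5-tetramethyl-1,3,2-dioxaborolan-2-yl)prop-2-en-1-ol | C=C(CO)B1OC(C)(C)C(C)(C)O1 | intermediate
6 | 2-(3-hydroxyprop-1-en-2-yl)-4-methoxy-5-methylphenol | COc1cc(C(=C)CO)c(O)cc1C | intermediate
7 | 2-{5-methoxy-4-methyl-2-[(2-methylpropanoyl)oxy]phenyl}prop-2-en-1-yl 2-methylpropanoate | COc1cc(C(=C)COC(=O)C(C)C)c(OC(=O)C(C)C)cc1C | intermediate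
8 | [(2S)-2-{5-methoxy-4-methyl-2-[(2-methylpropanoyl)oxy]phenyl}oxiran-2-yl]methyl 2-methylpropanoate | COc1cc([C@@]2(COC(=O)C(C)C)CO2)c(OC(=O)C(C)C)cc1C | target

Total step count: 4. Longest linear sequence: 4 (1 → 2 → 6 → 7 → 8).

## Three steps most likely to fail

**Step 4 (the new step).**
- Risks: the ee may be only moderate, because the ortho-substituted aryl ring is twisted out of conjugation.
- The electron-rich arene or the ArCH3 group may be over-oxidised.
- The iron Lewis acid may promote rearrangement of the epoxide to the aldehyde.

The fallback uses known chemistry only. It sets out from 6 and comes back at 8. Phase-transfer Schotten–Baumann acylation (isobutyryl chloride 1.0 equiv, 1 M NaOH, Bu4NHSO4, CH2Cl2, 0 °C) esterifies only the phenoxide. It gives 2-(3-hydroxyprop-1-en-2-yl)-4-methoxy-5-methylphenyl 2-methylpropanoate F1. Sharpless asymmetric epoxidation of this free allylic alcohol follows (Ti(OiPr)4 10 mol %, D-(−)-diisopropyl tartrate 12 mol %, cumene hydroperoxide, 4 Å sieves, CH2Cl2, −20 °C). The tartrate enantiomer is the one that turns 2-methylprop-2-en-1-ol into (R)-2-methylglycidol. The product is 2-[(2R)-2-(hydroxymethyl)oxiran-2-yl]-4-methoxy-5-methylphenyl 2-methylpropanoate F2. Its descriptor is R only because CH2OH ranks below the ring CH2; the spatial arrangement is that of 8. Acylation with isobutyric anhydride, DMAP and pyridine at 0 °C then gives 8.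

**Step 2.**
- Risks: α-selectivity in the protoboration may be incomplete.
- Boronate 5 may protodeboronate in aqueous base.
- Zerovalent palladium may ionise the product allylic alcohol, and the ortho-phenoxide would then close it to a benzofuran-type by-product.

The fallback replaces cross-coupling by carbomagnesiation. It sets out from 2 and comes back at 6. Silylation (TBSCl, imidazole, DMF) gives (2-bromo-4-methoxy-5-methylphenoxy)(tert-butyl)dimethylsilane F3. Mg turnings and LiCl in THF at 25 °C give [2-(tert-butyldimethylsilyloxy)-5-methoxy-4-methylphenyl]magnesium bromide F4. With CuI (10 mol %), F4 adds to the magnesium alkoxide of 3 (pre-formed with iPrMgCl). This is the classical copper-catalysed carbomagnesiation of propargyl alcohol, which puts the aryl group on the internal carbon. After an NH4Cl quench it gives 2-[2-(tert-butyldimethylsilyloxy)-5-methoxy-4-methylphenyl]prop-2-en-1-ol F5. Bu4NF in THF at 0 °C frees the phenol without acid and gives 6.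

**Step 1.**
- Risks: the para-methoxyphenol may be oxidised to the quinone.
- Dibromination may occur.
- Some bromination may occur at the crowded ortho position.

The fallback replaces electrophilic substitution by directed ortho-metalation. It sets out from 1 and comes back at 2. Diethylcarbamoyl chloride and NaH in THF give 4-methoxy-3-methylphenyl N,N-diethylcarbamate F6. sBuLi/TMEDA in THF at −78 °C removes the unhindered proton ortho to the carbamate and gives {2-[(diethylcarbamoyl)oxy]-5-methoxy-4-methylphenyl}lithium F7. A quench with 1,2-dibromoethane gives 2-bromo-4-methoxy-5-methylphenyl N,N-diethylcarbamate F8. NaOH in aqueous EtOH at reflux cleaves the carbamate and gives 2.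

## Further compounds
F1 | step 4 | 2-(3-hydroxyprop-1-en-2-yl)-4-methoxy-5-methylphenyl 2-methylpropanoate | COc1cc(C(=C)CO)c(OC(=O)C(C)C)cc1C
F2 | step 4 | 2-[(2R)-2-(hydroxymethyl)oxiran-2-yl]-4-methoxy-5-methylphenyl 2-methylpropanoate | COc1cc([C@@]2(CO)CO2)c(OC(=O)C(C)C)cc1C
F3 | step 2 | (2-bromo-4-methoxy-5-methylphenoxy)(tert-butyl)dimethylsilane | COc1cc(Br)c(O[Si](C)(C)C(C)(C)C)cc1C
F4 | step 2 | [2-(tert-butyldimethylsilyloxy)-5-methoxy-4-methylphenyl]magnesium bromide | COc1cc([Mg]Br)c(O[Si](C)(C)C(C)(C)C)cc1C
F5 | step 2 | 2-[2-(tert-butyldimethylsilyloxy)-5-methoxy-4-methylphenyl]prop-2-en-1-ol | COc1cc(C(=C)CO)c(O[Si](C)(C)C(C)(C)C)cc1C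
F6 | step 1 | 4-methoxy-3-methylphenyl N,N-diethylcarbamate | CCN(CC)C(=O)Oc1ccc(OC)c(C)c1
F7 | step 1 | {2-[(diethylcarbamoyl)oxy]-5-methoxy-4-methylphenyl}lithium | [Li]c1cc(OC)c(C)cc1OC(=O)N(CC)CC
F8 | step 1 | 2-bromo-4-methoxy-5-methylphenyl N,N-diethylcarbamate | CCN(CC)C(=O)Oc1cc(C)c(OC)cc1Br
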